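**Plan**

- Retrosynthetic cuts, in order: the angelate acyl C–O bond, the side-chain carbinol C–H (back to the aryl ketone), the C3 acetate, C2–C3 of ring B, the CH2–C bond to the borylmethyl group, the vinyl C–Br bond, the aryl O–vinyl C bond and the formyl C–aryl bond.
- Forward: ring A is bought as 4-hydroxyacetophenone and the chain is built on its phenol oxygen (ortho-formylation, oxa-Michael addition to methyl propiolate, α-bromination, borylmethyl Negishi coupling). Ring B closes last by C2–C3 bond formation, followed by O-acetylation, ketone reduction and angeloylation.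
- Enabling feature: in ring B, C3 is a secondary benzylic carbinol carbon and its neighbour C2 carries both the ring oxygen O1 and a 1-(methoxycarbonyl)vinyl group. The unit O–C3–C2–C(=CH2) is therefore the homoallylic alcohol left when a 2-(methoxycarbonyl)allyl boronate with aryloxy on its γ carbon adds to the ortho formyl group.
- Stereochemistry: C2/C3 cis follows from the boronate alkene geometry through a chair transition state, and the absolute sense at C3 (and with it C2) from (R)-TRIP. The (S) side-chain carbinol comes from Noyori transfer hydrogenation with the (S,S) catalyst, and the (Z) angelate is carried in intact from angelic acid.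

Key step: step 5

Assumption: (R)-TRIP is taken to direct the tethered allyl transfer to the Re face of the formyl group, the sense it shows with aryl aldehydes and allyl pinacolboronate in the intermolecular reaction; if the tether reverses this, (S)-TRIP is the catalyst.

**Route**

Step 1
Reactants: 1 4-hydroxyacetophenone
Product: 2 5-acetyl-2-hydroxybenzaldehyde
Conditions: MgCl2, Et3N, (CH2O)n, MeCN, reflux; then 1 M HCl
Reagents that add atoms: formaldehyde (as paraformaldehyde), C=O
Why: Magnesium phenoxide-directed ortho-formylation (Casnati–Skattebøl), in which the chelated phenoxide is hydroxymethylated at the free ortho position (para is blocked by the acetyl group) and the benzylic alkoxide is then oxidised by a second formaldehyde through hydride transfer.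

Step 2
Reactants: 2 5-acetyl-2-hydroxybenzaldehyde; 3 methyl propiolate
Product: 4 methyl (E)-3-(4-acetyl-2-formylphenoxy)prop-2-enoate
Conditions: N-methylmorpholine, CH2Cl2, 0 °C to rt
Reagents that add atoms: none
Why: Amine-mediated oxa-Michael addition of the acidic phenol to the ynoate should give the trans β-aryloxyacrylate, a reaction that is routine for salicylaldehydes and in which the weak base leaves the aldehyde and the ketone untouched.

Step 3
Reactants: 4 methyl (E)-3-(4-acetyl-2-formylphenoxy)prop-2-enoate
Product: 6 methyl (Z)-3-(4-acetyl-2-formylphenoxy)-2-bromoprop-2-enoate, via dibromide 5 (not isolated)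
Conditions: Br2, CH2Cl2, 0 °C, dark; then Et3N, 0 °C to rt
Reagents that add atoms: bromine, BrBr
Why: Bromine addition across the enol ether double bond followed by E1cB dehydrobromination (the standard route to α-halo-β-alkoxyacrylates) should give, through the reversible carbanion stage, the more stable isomer with bromine cis to the aryloxy group, while in the absence of acid the methyl ketone should not enolise and brominate.

Step 4
Reactants: 6 methyl (Z)-3-(4-acetyl-2-formylphenoxy)-2-bromoprop-2-enoate; 7 2-(iodomethyl)-4,4,5,5-tetramethyl-1,3,2-dioxaborolane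
Product: 9 methyl (E)-3-(4-acetyl-2-formylphenoxy)-2-[(4,4,5,5-tetramethyl-1,3,2-dioxaborolan-2-yl)methyl]prop-2-enoate, via borylmethylzinc iodide 8 (not isolated)
Conditions: 7, Zn dust (TMSCl-activated), THF, rt; then 6, Pd(dba)2 (5 mol %), SPhos (10 mol %), THF, 0 °C to rt; cold aqueous Na2EDTA work-up
Reagents that add atoms: none
Why: Negishi cross-coupling of Knochel's (pinacolboryl)methylzinc iodide with the activated alkenyl bromide proceeds with retention of alkene geometry, so the CH2B group ends up cis to the aryloxy group, and the alkylzinc iodide does not add to the aldehyde, ketone or ester while the electron-poor allylboronate should survive brief contact with zinc salts at low temperature.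

Step 5
Reactants: 9 methyl (E)-3-(4-acetyl-2-formylphenoxy)-2-[(4,4,5,5-tetramethyl-1,3,2-dioxaborolan-2-yl)methyl]prop-2-enoate
Product: 11 methyl 2-[(2S,3S)-5-acetyl-3-hydroxy-2,3-dihydro-1-benzofuran-2-yl]prop-2-enoate, via pinacol borate 10 (not isolated)
Conditions: (R)-TRIP [(R)-3,3′-bis(2,4,6-triisopropylphenyl)-1,1′-binaphthyl-2,2′-diyl hydrogen phosphate] (10 mol %), 4 Å MS, toluene, 0 °C to rt; then pH 7 phosphate buffer
Reagents that add atoms: none
Why: Proposed new method: the phosphoric acid should hydrogen-bond to a pinacol oxygen and so raise the Lewis acidity of boron, the aldehyde oxygen then binds boron and the allyl unit is transferred through a six-membered chair in which the aryloxy-bearing γ carbon bonds to the formyl carbon while the double bond moves to the exocyclic methylene, the closest known reactions being the chiral phosphoric acid-catalysed allylboration of aryl aldehydes with allyl pinacolboronates, the acid-catalysed additions of 2-alkoxycarbonyl allylboronates and the intramolecular allylboration of ω-oxo allylboronates, none of which has been run on a tethered 2-ester γ-aryloxy boronate. Ring B closes by 5-exo-trig attack on the formyl carbon, with C3a and C7a of the arene acting as a rigid two-atom tether. C2 is fixed relative to C3 by the alkene geometry, because the aryloxy group cis to CH2B must sit axial in the chair, which forces the aryl carbon of the aldehyde equatorial and leaves the new hydroxyl and the acrylate unit on the same face, so only the cis ring can form. C3 is set as (S) by the catalyst, which should steer the γ carbon to the Re face of the aldehyde as (R)-TRIP does in intermolecular cases. The step needs catalyst control over the racemic background reaction, which the deactivating 2-ester and the push-pull enol ether should secure by making the uncatalysed transfer slow, and it needs aldehyde over ketone selectivity, which the tether guarantees because the acetyl carbon cannot be reached.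

Step 6
Reactants: 11 methyl 2-[(2S,3S)-5-acetyl-3-hydroxy-2,3-dihydro-1-benzofuran-2-yl]prop-2-enoate
Product: 12 methyl 2-[(2S,3S)-3-acetoxy-5-acetyl-2,3-dihydro-1-benzofuran-2-yl]prop-2-enoate
Conditions: Ac2O, pyridine, CH2Cl2, 0 °C to rt
Reagents that add atoms: acetic anhydride, CC(=O)OC(C)=O
Why: Pyridine-mediated O-acetylation of the secondary benzylic alcohol leaves the C3–O bond intact and so retains configuration, prompt acylation blocks lactonisation onto the cis ester, and DMAP is left out because a nucleophilic amine could attack the acrylate in SN2′ fashion and expel the aryloxide.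

Step 7
Reactants: 12 methyl 2-[(2S,3S)-3-acetoxy-5-acetyl-2,3-dihydro-1-benzofuran-2-yl]prop-2-enoate
Product: 13 methyl 2-[(2S,3S)-3-acetoxy-5-[(1S)-1-hydroxyethyl]-2,3-dihydro-1-benzofuran-2-yl]prop-2-enoate
Conditions: RuCl[(S,S)-TsDPEN](p-cymene) (1 mol %), HCO2H/Et3N (5:2), EtOAc, rt
Reagents that add atoms: none
Why: Noyori asymmetric transfer hydrogenation, in which the ruthenium hydride and the ligand NH of the (S,S) catalyst deliver hydrogen to the Re face of the aryl methyl ketone through the six-membered outer-sphere transition state, should give the (S) carbinol as with acetophenones while leaving the acrylate C=C bond and the esters alone.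

Step 8
Reactants: 13 methyl 2-[(2S,3S)-3-acetoxy-5-[(1S)-1-hydroxyethyl]-2,3-dihydro-1-benzofuran-2-yl]prop-2-enoate; 14 angelic acid [(Z)-2-methylbut-2-enoic acid]
Product: 16 methyl 2-[(2S,3S)-3-acetoxy-5-[(1S)-1-{[(2Z)-2-methylbut-2-enoyl]oxy}ethyl]-2,3-dihydro-1-benzofuran-2-yl]prop-2-enoate (CNP0168827.1), via mixed anhydride 15 (not isolated)
Conditions: 14, 2,4,6-trichlorobenzoyl chloride, Et3N, toluene, rt; then 13, 75 °C
Reagents that add atoms: none
Why: Mixed-anhydride esterification of Yamaguchi type, in which the alcohol attacks the unhindered angeloyl carbonyl of the 2,4,6-trichlorobenzoic mixed anhydride, leaves the carbinol C–O bond untouched so the (S) centre is retained, and is run thermally without DMAP to avoid the conjugate addition–elimination that turns angelates into tiglates.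

**Compound list**

1 | 4-hydroxyacetophenone | CC(=O)c1ccc(O)cc1 | starting material
2 | 5-acetyl-2-hydroxybenzaldehyde | CC(=O)c1ccc(O)c(C=O)c1 | intermediate
3 | methyl propiolate | C#CC(=O)OC | starting material
4 | methyl (E)-3-(4-acetyl-2-formylphenoxy)prop-2-enoate | COC(=O)/C=C/Oc1ccc(C(C)=O)cc1C=O | intermediate
5 | methyl 3-(4-acetyl-2-formylphenoxy)-2,3-dibromopropanoate (racemic; both stereocentres are lost on elimination) | COC(=O)C(Br)C(Br)Oc1ccc(C(C)=O)cc1C=O | intermediate
6 | methyl (Z)-3-(4-acetyl-2-formylphenoxy)-2-bromoprop-2-enoate (Br cis to aryloxy) | COC(=O)/C(Br)=C/Oc1ccc(C(C)=O)cc1C=O | intermediate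
7 | 2-(iodomethyl)-4,4,5,5-tetramethyl-1,3,2-dioxaborolane | CC1(C)OB(CI)OC1(C)C | starting material
8 | [(4,4,5,5-tetramethyl-1,3,2-dioxaborolan-2-yl)methyl]zinc iodide | CC1(C)OB(C[Zn]I)OC1(C)C | intermediate
9 | methyl (E)-3-(4-acetyl-2-formylphenoxy)-2-[(4,4,5,5-tetramethyl-1,3,2-dioxaborolan-2-yl)methyl]prop-2-enoate (CH2B cis to aryloxy) | COC(=O)/C(CB1OC(C)(C)C(C)(C)O1)=C/Oc1ccc(C(C)=O)cc1C=O | intermediate
10 | methyl 2-[(2S,3S)-5-acetyl-3-[(4,4,5,5-tetramethyl-1,3,2-dioxaborolan-2-yl)oxy]-2,3-dihydro-1-benzofuran-2-yl]prop-2-enoate | C=C(C(=O)OC)[C@@H]1Oc2ccc(C(C)=O)cc2[C@@H]1OB1OC(C)(C)C(C)(C)O1 | intermediate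
11 | methyl 2-[(2S,3S)-5-acetyl-3-hydroxy-2,3-dihydro-1-benzofuran-2-yl]prop-2-enoate | C=C(C(=O)OC)[C@@H]1Oc2ccc(C(C)=O)cc2[C@@H]1O | intermediate
12 | methyl 2-[(2S,3S)-3-acetoxy-5-acetyl-2,3-dihydro-1-benzofuran-2-yl]prop-2-enoate | C=C(C(=O)OC)[C@@H]1Oc2ccc(C(C)=O)cc2[C@@H]1OC(C)=O | intermediate
13 | methyl 2-[(2S,3S)-3-acetoxy-5-[(1S)-1-hydroxyethyl]-2,3-dihydro-1-benzofuran-2-yl]prop-2-enoate | C=C(C(=O)OC)[C@@H]1Oc2ccc([C@H](C)O)cc2[C@@H]1OC(C)=O | intermediate
14 | angelic acid, (Z)-2-methylbut-2-enoic acid | C/C=C(/C)C(=O)O | starting material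
15 | (Z)-2-methylbut-2-enoic 2,4,6-trichlorobenzoic anhydride | C/C=C(/C)C(=O)OC(=O)c1c(Cl)cc(Cl)cc1Cl | intermediate
16 | methyl 2-[(2S,3S)-3-acetoxy-5-[(1S)-1-{[(2Z)-2-methylbut-2-enoyl]oxy}ethyl]-2,3-dihydro-1-benzofuran-2-yl]prop-2-enoate | C=C(C(=O)OC)[C@@H]1Oc2ccc([C@H](C)OC(=O)/C(C)=C\C)cc2[C@@H]1OC(C)=O | target

**Step count and risks**

Total step count: 8. Longest linear sequence: 8 steps (1 to 16).

Steps most likely to fail:

1. Step 5. The acid may not accelerate allyl transfer from the electron-poor push-pull boronate enough to outrun the uncatalysed racemic closure, or it may discriminate the aldehyde faces poorly in the tethered transition state. Acid-promoted lactonisation onto the cis ester or dehydration towards the aromatic benzofuran could also erode the product. The fallback sets out from 9. Cyclisation with Sc(OTf)3 (10 mol %) in CH2Cl2 at −78 to 0 °C, a Lewis acid activation established for 2-alkoxycarbonyl allylboronates, should give the racemic cis pinacol borate F1, with the cis relationship still imposed by the chair. Buffered hydrolysis gives racemic cis methyl 2-(5-acetyl-3-hydroxy-2,3-dihydro-1-benzofuran-2-yl)prop-2-enoate F2. Kinetic resolution with Candida antarctica lipase B and vinyl acetate in tert-butyl methyl ether at rt should, by the empirical rule for lipases and aryl carbinols, acetylate the (3S) enantiomer and leave the (2R,3R)-alcohol F3 behind. The acetate formed is 12, where the fallback rejoins the route.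

2. Step 4. The divalent zinc halide formed in the coupling may trigger premature, racemic ring closure of the freshly formed aldehyde boronate, and slow transmetalation may allow protodezincation or protodeboronation. The fallback sets out from 6 and avoids zinc altogether. Stille coupling with (tributylstannyl)methanol (Pd(PPh3)4, dioxane, 80 °C) should give methyl (E)-3-(4-acetyl-2-formylphenoxy)-2-(hydroxymethyl)prop-2-enoate F4. Methyl chloroformate and pyridine in CH2Cl2 at 0 °C convert it into the allylic methyl carbonate, methyl (E)-3-(4-acetyl-2-formylphenoxy)-2-{[(methoxycarbonyl)oxy]methyl}prop-2-enoate F5. Miyaura allylic borylation with bis(pinacolato)diboron and Pd(dba)2 in DMSO at 50 °C should place boron on the unhindered CH2 terminus of the π-allyl intermediate and return 9.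

3. Step 8. The (Z)-2-methylbut-2-enoyl unit may isomerise to the (E) tigloyl unit during activation, acyl transfer to the secondary benzylic alcohol may be slow, and the electron-rich benzylic centre may ionise on heating. The fallback sets out from 12. Transfer hydrogenation with RuCl[(R,R)-TsDPEN](p-cymene) in HCO2H/Et3N should give the epimeric carbinol, methyl 2-[(2S,3S)-3-acetoxy-5-[(1R)-1-hydroxyethyl]-2,3-dihydro-1-benzofuran-2-yl]prop-2-enoate F6. Mitsunobu esterification with angelic acid 14 (PPh3, diisopropyl azodicarboxylate, toluene, 0 °C) forms the ester with inversion at the carbinol carbon and without any base or nucleophilic catalyst that could isomerise the angelate, returning to the route at 16.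

**Further compounds**

F1 | step 5 | racemic cis methyl 2-{5-acetyl-3-[(4,4,5,5-tetramethyl-1,3,2-dioxaborolan-2-yl)oxy]-2,3-dihydro-1-benzofuran-2-yl}prop-2-enoate | C=C(C(=O)OC)[C@@H]1Oc2ccc(C(C)=O)cc2[C@@H]1OB1OC(C)(C)C(C)(C)O1.C=C(C(=O)OC)[C@H]1Oc2ccc(C(C)=O)cc2[C@H]1OB1OC(C)(C)C(C)(C)O1
F2 | step 5 | racemic cis methyl 2-(5-acetyl-3-hydroxy-2,3-dihydro-1-benzofuran-2-yl)prop-2-enoate | C=C(C(=O)OC)[C@@H]1Oc2ccc(C(C)=O)cc2[C@@H]1O.C=C(C(=O)OC)[C@H]1Oc2ccc(C(C)=O)cc2[C@H]1O
F3 | step 5 | methyl 2-[(2R,3R)-5-acetyl-3-hydroxy-2,3-dihydro-1-benzofuran-2-yl]prop-2-enoate | C=C(C(=O)OC)[C@H]1Oc2ccc(C(C)=O)cc2[C@H]1O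
F4 | step 4 | methyl (E)-3-(4-acetyl-2-formylphenoxy)-2-(hydroxymethyl)prop-2-enoate | COC(=O)/C(CO)=C/Oc1ccc(C(C)=O)cc1C=O
F5 | step 4 | methyl (E)-3-(4-acetyl-2-formylphenoxy)-2-{[(methoxycarbonyl)oxy]methyl}prop-2-enoate | COC(=O)/C(COC(=O)OC)=C/Oc1ccc(C(C)=O)cc1C=O
F6 | step 8 | methyl 2-[(2S,3S)-3-acetoxy-5-[(1R)-1-hydroxyethyl]-2,3-dihydro-1-benzofuran-2-yl]prop-2-enoate | C=C(C(=O)OC)[C@@H]1Oc2ccc([C@@H](C)O)cc2[C@@H]1OC(C)=O
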